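The product levels off near 60.6% in both earlier runs, and I want to know what part of the substrate has reacted at the end in cedar, maple and ash, which differ from those runs in their scavenger charge.

| setting | Friday's | Thursday's | cedar | maple | ash |
|---|---|---|---|---|---|
| substrate | 0.050 M | 0.050 M | 0.050 M | 0.050 M | 0.050 M |
| reagent | 0.060 M | 0.060 M | 0.0600 M | 0.0600 M | 0.0600 M |
| scavenger | 0.054 M | 0.12 M | 0.110 M | 0.170 M | 0.0750 M |
| initiator | 0.75 mM | 0.75 mM | 0.75 mM | 0.75 mM | 0.75 mM |
| radical scavenger | 0.49 mM | 0.49 mM | 0.49 mM | 0.49 mM | 0.49 mM |
| remark | run made earlier | run made earlier |  |  |  |
| time |  |  | 8.0 d | 8.0 d | 8.0 d |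

- Friday's (time / d: substrate / %, product / %): 1.67: 44.2, 53.9; 3.00: 38.9, 58.8; 5.00: 37.1, 60.1; 6.00: 37.3, 61.0; 8.00: 38.0, 61.1
- Thursday's (time / d: substrate / %, product / %): 0.625: 75.4, 21.1; 2.08: 43.0, 56.5; 4.00: 38.3, 60.3; 6.00: 36.7, 61.0; 8.00: 37.3, 60.2

(readings scatter by 0.5 percentage points)

- the numbers in the tables scatter by 0.5 percentage points (one standard deviation)

1. part of the substrate that has reacted at the end, cedar
2. part of the substrate that has reacted at the end, maple
3. part of the substrate that has reacted at the end, ash
4. what raising the concentration of scavenger from its lowest to its highest value here does to the part of the substrate that has reacted (changes below 5 percentage points count as none) (it falls / it rises / no change)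

I average the readings from 4.00 d on. Substrate then stands at 37.5% in Friday's run, with 0.054 M scavenger, and at 37.4% in Thursday's, with 0.12 M, and these two readings match. My first way to the asked number is therefore the substrate lost, 62.5%.

My second way starts from the charges. I suppose a chain reaction in which each initiator, once decomposed, gives two radicals and each radical scavenger catches one. The remaining radicals must then end by termination, holding substrate in a form that neither column shows. From the charges I reckon 2.02% as the radical surplus: two radicals for each initiator, less one for each radical scavenger, in percent of the substrate charged. Added to the product, it gives 62.6% reacted, which agrees with the substrate lost. The gap in the readings, 1.9 percentage points, carries a scatter of about 0.29 points, so the surplus is a fair account of it. The surplus accounts for 2.02% of the substrate charged and tells me nothing about how the scavenger bears on the product. My ground for the scavenger is therefore the match between Friday's and Thursday's runs. On that match I commit to 62.5% for cedar, maple and ash, and for maple this is an extrapolation, as its charge lies beyond Thursday's.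

The forecast gives 62.5% for cedar, 62.5% for maple and 62.5% for ash, with the trend no change, holding that “the scavenger has no visible effect on it over a twofold range”.

The simulation gives 62.8%, 62.8% and 62.8%, and the trend is no change, so the forecast stands.

    initiator → 2 initiating radical (k = 1.02 × 10⁻⁵ s⁻¹)
    substrate + initiating radical → capped initiator + first chain carrier (k = 19800 L mol⁻¹ s⁻¹)
    reagent + first chain carrier → product + second chain carrier (k = 1990 L mol⁻¹ s⁻¹)
    substrate + second chain carrier → released group + first chain carrier (k = 726 L mol⁻¹ s⁻¹)
    2 first chain carrier → ended chains A (k = 4.00 × 10⁷ L mol⁻¹ s⁻¹)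
    substrate + released group ⇌ idle adduct, settled at all times (K = 387 L mol⁻¹)
    scavenger + released group → scavenged by-product (k = 0.0360 L mol⁻¹ s⁻¹)
    second chain carrier + radical scavenger → ended chains B (k = 7.17 × 10⁷ L mol⁻¹ s⁻¹)
    2 reagent → homo dimer (k = 1.30 × 10⁻⁴ L mol⁻¹ s⁻¹)

In cedar the step of substrate with second chain carrier has 99% of its turnover behind it by 4.00 d, and the half-life of substrate by that step lengthens from 0.77 d at 0.762 d to 580 d at 8.00 d, when 0.533% of the reagent and 0.0867% of the initiator are left. Meanwhile the scavenger takes up released group, ending with 82.4% of its charge in maple and 60.1% in ash. Ended chains A, each counted as two, stand at 2.02% in cedar, matching the surplus of 2.02%. In the neighbour of cedar charged with 0.0019 M initiator, the surplus becomes 6.62%; the computed ended chains A there are 6.61%, with 92.4% of the substrate reacted.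

All runs were generated by integration for substances that don't exist, noise included.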